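**Retrosynthetic overview**

- The target is a (2S,4R)-7,3',4'-trihydroxyflavan (rings A, B, C; 2,4-trans) bonded from C4 to C8 of (−)-epigallocatechin (benzo ring D, trihydroxyphenyl ring E, pyran ring F). The last step removes nine benzyl ethers.
- The C2–aryl bond to ring B is cut to a C2 oxocarbenium ion, made from a 2-ethoxychroman, and an aryltrifluoroborate. Attack opposite the C4 aryl gives the 2,4-trans flavan, which an endo cycloaddition of a styrene would not.
- Ring C is cut at O1–C2 and C3–C4 by a retro-[4+2]. The strategy rests on the O1–C8a=C4a–C4 unit of ring C fused to ring A: it is a masked ortho-quinone methide of ring A whose methide carbon C4 already carries C8 of ring D. The partner is ethyl vinyl ether under a chiral phosphoric acid.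
- The C4–C8(ring D) bond comes from 8-lithio hexa-O-benzyl-epigallocatechin and a silyl-protected 4-benzyloxysalicylaldehyde.
- Ring order: rings A, B, D, E and F are bought; ring C is the only ring made (step 7), and ring B is attached after it (step 9).

Key step: step 7

Assumption: the (R)-configured phosphoric acid in step 7 is taken to be the enantiomer that leads to (4R); the sense of induction must be confirmed, and the (S)-acid would be used in the same step if it is the other way round.

**Route**

Step 1
Reactants: 1 (−)-epigallocatechin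
Product: 2 5,7,3',4',5'-penta-O-benzyl-(−)-epigallocatechin (free 3-OH)
Conditions: BnBr (5.5 equiv), K2CO3, degassed DMF, Ar, 0 °C → rt
Reagents that add atoms: benzyl bromide, BrCc1ccccc1
Why: Williamson etherification in which carbonate deprotonates only the five phenols and not the C3 alcohol, and the mild base at room temperature under argon should avoid C2 epimerisation and oxidation of ring E, so the (2R,3R) centres are carried through unchanged.

Step 2
Reactants: 2 5,7,3',4',5'-penta-O-benzyl-(−)-epigallocatechin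
Product: 3 3,5,7,3',4',5'-hexa-O-benzyl-(−)-epigallocatechin
Conditions: NaH, BnBr, Bu4NI (cat.), THF–DMF, 0 °C → rt
Reagents that add atoms: benzyl bromide, BrCc1ccccc1
Why: Williamson etherification of the secondary alkoxide, which cannot epimerise C2 because no free phenol is left to open ring F through a quinone methide.

Step 3
Reactants: 3 3,5,7,3',4',5'-hexa-O-benzyl-(−)-epigallocatechin
Product: 4 8-bromo-3,5,7,3',4',5'-hexa-O-benzyl-(−)-epigallocatechin
Conditions: NBS (1.0 equiv), CH2Cl2, −78 → 0 °C
Reagents that add atoms: N-bromosuccinimide, O=C1CCC(=O)N1Br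
Why: Electrophilic aromatic bromination, in which C8 of ring D is the more reactive free position of 5,7-di-O-benzyl flavan-3-ol ethers, so one equivalent of NBS at low temperature should brominate there and leave C6 and ring E alone.

Step 4
Reactants: 5 4-(benzyloxy)-2-hydroxybenzaldehyde
Product: 6 4-(benzyloxy)-2-(tert-butyldimethylsilyloxy)benzaldehyde
Conditions: TBSCl, imidazole, DMF, rt
Reagents that add atoms: tert-butyldimethylsilyl chloride, CC(C)(C)[Si](C)(C)Cl
Why: Imidazole-promoted silylation masks the acidic phenol that would quench the aryllithium of step 5, and the silyl ether can later be removed by fluoride without acid.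

Step 5
Reactants: 4 8-bromo-3,5,7,3',4',5'-hexa-O-benzyl-(−)-epigallocatechin; 6 4-(benzyloxy)-2-(tert-butyldimethylsilyloxy)benzaldehyde
Product: 8 [4-(benzyloxy)-2-(tert-butyldimethylsilyloxy)phenyl](hexa-O-benzyl-epigallocatechin-8-yl)methanol (both carbinol epimers), via 8-lithio-hexa-O-benzyl-epigallocatechin 7 (not isolated)
Conditions: n-BuLi (1.05 equiv), THF, −78 °C; then 6, −78 °C; sat. aq NH4Cl at −78 °C
Reagents that add atoms: none
Why: Bromine–lithium exchange at −78 °C is faster than deprotonation next to the benzyl ethers, and 1,2-addition of the 2,6-dialkoxyaryllithium to the aldehyde makes the C4–C8(ring D) bond, the carbinol centre being left as a mixture because it becomes planar in step 7 and the cold quench keeping the silyl group on the phenol.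

Step 6
Reactants: 8 [4-(benzyloxy)-2-(tert-butyldimethylsilyloxy)phenyl](hexa-O-benzyl-epigallocatechin-8-yl)methanol
Product: 9 [4-(benzyloxy)-2-hydroxyphenyl](hexa-O-benzyl-epigallocatechin-8-yl)methanol (both carbinol epimers)
Conditions: Bu4NF, AcOH (1:1), THF, 0 °C; chromatography on Et3N-deactivated silica
Reagents that add atoms: none
Why: Fluoride-mediated desilylation of the aryl silyl ether, buffered with acetic acid so that the ionisation-prone diarylcarbinol meets neither strong base nor strong acid, and any isomer in which silicon has moved to the carbinol oxygen should give the same diol.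

Step 7
Reactants: 9 [4-(benzyloxy)-2-hydroxyphenyl](hexa-O-benzyl-epigallocatechin-8-yl)methanol; 10 ethyl vinyl ether
Product: 12 (2R,4R)-7-(benzyloxy)-2-ethoxy-4-(hexa-O-benzyl-epigallocatechin-8-yl)chroman (2,4-cis acetal), via ortho-quinone methide 11 (not isolated)
Conditions: 10 (5 equiv), (R)-3,3'-bis(2,4,6-triisopropylphenyl)-1,1'-binaphthyl-2,2'-diyl hydrogen phosphate (10 mol %), 4 Å MS, toluene, −20 → 0 °C
Reagents that add atoms: none
Why: The phosphoric acid protonates the carbinol of 9 and water leaves, giving ortho-quinone methide 11, which stays hydrogen-bonded (in the limit ion-paired) to the chiral phosphate through its ring A oxygen. The nucleophilic CH2 terminus of ethyl vinyl ether adds to the methide carbon C4 and the oxygen-bearing carbon is captured by O1 in a concerted, asynchronous inverse-demand hetero-Diels–Alder reaction; the closest known reaction type is the chiral Brønsted acid-catalysed [4+2] cycloaddition of ortho-quinone methides generated from ortho-hydroxybenzhydrols with enol ethers, enamides and styrenes. Ring C is closed by the cycloaddition itself as a six-membered ring (in the stepwise limit, a 6-endo-trig attack of O1 on the ethoxy-oxocarbenium carbon). C4 is set by the catalyst, whose 3,3'-aryl groups block one face of the planar methide so that the alkene should add to the face giving (4R), while C2 is set by the endo approach of the ethoxy group (2,4-cis) and is of no consequence because it is destroyed in step 9. The step needs facial selectivity at C4 (catalyst, with the stereocentres of ring F as a remote second influence), regioselectivity (fixed by the polarity of the two partners) and site selectivity, which is secured because only ring A carries a free phenol while every oxygen of rings D and E is benzylated, so only one quinone methide and one chroman can form.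

Step 8
Reactants: 13 4-bromo-1,2-bis(benzyloxy)benzene
Product: 16 potassium [3,4-bis(benzyloxy)phenyl]trifluoroborate, via 3,4-bis(benzyloxy)phenyllithium 14 (not isolated), via lithium aryl(triisopropoxy)borate 15 (not isolated)
Conditions: n-BuLi, THF, −78 °C; B(OiPr)3, −78 °C → rt; aq KHF2, rt; recrystallisation from acetone–Et2O
Reagents that add atoms: triisopropyl borate, CC(C)OB(OC(C)C)OC(C)C; potassium hydrogen difluoride, [K+].[F-].F
Why: Bromine–lithium exchange, borylation with the trialkyl borate and fluoride exchange with KHF2 is the standard one-pot route to a crystalline potassium aryltrifluoroborate, and the benzyl ethers are inert to all three operations.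

Step 9
Reactants: 12 (2R,4R)-7-(benzyloxy)-2-ethoxy-4-(hexa-O-benzyl-epigallocatechin-8-yl)chroman; 16 potassium [3,4-bis(benzyloxy)phenyl]trifluoroborate
Product: 18 (2S,4R)-7-(benzyloxy)-2-[3,4-bis(benzyloxy)phenyl]-4-(hexa-O-benzyl-epigallocatechin-8-yl)chroman (2,4-trans; the nona-O-benzyl ether of the target), via chroman-2-ylium ion 17 (not isolated)
Conditions: BF3·OEt2 (2 equiv), 16 (2 equiv), MeCN–CH2Cl2, −40 → 0 °C; aq NaHCO3
Reagents that add atoms: none
Why: BF3 removes the ethoxy group to give oxocarbenium ion 17, to which the electron-rich aryltrifluoroborate (as its aryldifluoroborane) transfers its ipso carbon in a Lewis acid-promoted acetal–organotrifluoroborate coupling that fixes the position of attachment on ring B, and axial attack on the half-chair cation from the face opposite the bulky C4 aryl group should set C2 as (2S), 2,4-trans, under kinetic control at low temperature, both acetal epimers converging on the same cation.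

Step 10
Reactants: 18 (2S,4R)-7-(benzyloxy)-2-[3,4-bis(benzyloxy)phenyl]-4-(hexa-O-benzyl-epigallocatechin-8-yl)chroman
Product: 19 8-[(2S,4R)-2-(3,4-dihydroxyphenyl)-7-hydroxychroman-4-yl]-(−)-epigallocatechin (CNP0211965.1)
Conditions: H2 (1 atm), Pd(OH)2/C, degassed THF–MeOH–H2O, rt; filtration under Ar, lyophilisation
Reagents that add atoms: none
Why: Catalytic hydrogenolysis cleaves the nine O–benzyl bonds (eight aryl ethers and one alkyl ether) while the cyclic benzylic C2–O1 bonds of rings C and F and the C4–C8 bond should not be broken under neutral conditions at 1 atm, so the four stereocentres are unchanged.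

**Compound list**

1 | (−)-epigallocatechin | Oc1cc(O)c2c(c1)O[C@H](c1cc(O)c(O)c(O)c1)[C@H](O)C2 | starting material
2 | 5,7,3',4',5'-penta-O-benzyl-(−)-epigallocatechin | c1c(OCc3ccccc3)cc(OCc3ccccc3)c2c1O[C@H](c1cc(OCc3ccccc3)c(OCc3ccccc3)c(OCc3ccccc3)c1)[C@H](O)C2 | intermediate
3 | 3,5,7,3',4',5'-hexa-O-benzyl-(−)-epigallocatechin | c1c(OCc3ccccc3)cc(OCc3ccccc3)c2c1O[C@H](c1cc(OCc3ccccc3)c(OCc3ccccc3)c(OCc3ccccc3)c1)[C@H](OCc3ccccc3)C2 | intermediate
4 | 8-bromo-3,5,7,3',4',5'-hexa-O-benzyl-(−)-epigallocatechin | Brc1c(OCc3ccccc3)cc(OCc3ccccc3)c2c1O[C@H](c1cc(OCc3ccccc3)c(OCc3ccccc3)c(OCc3ccccc3)c1)[C@H](OCc3ccccc3)C2 | intermediate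
5 | 4-(benzyloxy)-2-hydroxybenzaldehyde | O=Cc1ccc(OCc2ccccc2)cc1O | starting material
6 | 4-(benzyloxy)-2-(tert-butyldimethylsilyloxy)benzaldehyde | O=Cc1ccc(OCc2ccccc2)cc1O[Si](C)(C)C(C)(C)C | intermediate
7 | 8-lithio-hexa-O-benzyl-epigallocatechin | [Li]c1c(OCc3ccccc3)cc(OCc3ccccc3)c2c1O[C@H](c1cc(OCc3ccccc3)c(OCc3ccccc3)c(OCc3ccccc3)c1)[C@H](OCc3ccccc3)C2 | intermediate (not isolated)
8 | [4-(benzyloxy)-2-(tert-butyldimethylsilyloxy)phenyl](hexa-O-benzyl-epigallocatechin-8-yl)methanol, carbinol epimers | OC(c1ccc(OCc3ccccc3)cc1O[Si](C)(C)C(C)(C)C)c1c(OCc3ccccc3)cc(OCc3ccccc3)c2c1O[C@H](c1cc(OCc3ccccc3)c(OCc3ccccc3)c(OCc3ccccc3)c1)[C@H](OCc3ccccc3)C2 | intermediate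
9 | [4-(benzyloxy)-2-hydroxyphenyl](hexa-O-benzyl-epigallocatechin-8-yl)methanol, carbinol epimers | OC(c1ccc(OCc3ccccc3)cc1O)c1c(OCc3ccccc3)cc(OCc3ccccc3)c2c1O[C@H](c1cc(OCc3ccccc3)c(OCc3ccccc3)c(OCc3ccccc3)c1)[C@H](OCc3ccccc3)C2 | intermediate
10 | ethyl vinyl ether | C=COCC | starting material
11 | (E)-3-(benzyloxy)-6-[(hexa-O-benzyl-epigallocatechin-8-yl)methylidene]cyclohexa-2,4-dien-1-one (ortho-quinone methide) | O=C1C=C(OCc3ccccc3)C=C/C1=C\c1c(OCc3ccccc3)cc(OCc3ccccc3)c2c1O[C@H](c1cc(OCc3ccccc3)c(OCc3ccccc3)c(OCc3ccccc3)c1)[C@H](OCc3ccccc3)C2 | intermediate (not isolated)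
12 | (2R,4R)-7-(benzyloxy)-2-ethoxy-4-(hexa-O-benzyl-epigallocatechin-8-yl)chroman | c1ccccc1COc1ccc2c(c1)O[C@@H](OCC)C[C@H]2c1c(OCc3ccccc3)cc(OCc3ccccc3)c2c1O[C@H](c1cc(OCc3ccccc3)c(OCc3ccccc3)c(OCc3ccccc3)c1)[C@H](OCc3ccccc3)C2 | intermediate
13 | 4-bromo-1,2-bis(benzyloxy)benzene | Brc1ccc(OCc2ccccc2)c(OCc2ccccc2)c1 | starting material
14 | 3,4-bis(benzyloxy)phenyllithium | [Li]c1ccc(OCc2ccccc2)c(OCc2ccccc2)c1 | intermediate (not isolated)
15 | lithium [3,4-bis(benzyloxy)phenyl]triisopropoxyborate | [Li+].CC(C)O[B-](OC(C)C)(OC(C)C)c1ccc(OCc2ccccc2)c(OCc2ccccc2)c1 | intermediate (not isolated)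
16 | potassium [3,4-bis(benzyloxy)phenyl]trifluoroborate | [K+].F[B-](F)(F)c1ccc(OCc2ccccc2)c(OCc2ccccc2)c1 | intermediate
17 | (4R)-7-(benzyloxy)-4-(hexa-O-benzyl-epigallocatechin-8-yl)-3,4-dihydrochromen-1-ylium ethoxytrifluoroborate (C2 oxocarbenium ion) | CCO[B-](F)(F)F.c1ccccc1COc1ccc2c(c1)[O+]=CC[C@H]2c1c(OCc3ccccc3)cc(OCc3ccccc3)c2c1O[C@H](c1cc(OCc3ccccc3)c(OCc3ccccc3)c(OCc3ccccc3)c1)[C@H](OCc3ccccc3)C2 | intermediate (not isolated)
18 | (2S,4R)-7-(benzyloxy)-2-[3,4-bis(benzyloxy)phenyl]-4-(hexa-O-benzyl-epigallocatechin-8-yl)chroman | c1ccccc1COc1ccc2c(c1)O[C@H](c1ccc(OCc3ccccc3)c(OCc3ccccc3)c1)C[C@H]2c1c(OCc3ccccc3)cc(OCc3ccccc3)c2c1O[C@H](c1cc(OCc3ccccc3)c(OCc3ccccc3)c(OCc3ccccc3)c1)[C@H](OCc3ccccc3)C2 | intermediate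
19 | 8-[(2S,4R)-2-(3,4-dihydroxyphenyl)-7-hydroxychroman-4-yl]-(−)-epigallocatechin | Oc1ccc2c(c1)O[C@H](c1ccc(O)c(O)c1)C[C@H]2c1c(O)cc(O)c2c1O[C@H](c1cc(O)c(O)c(O)c1)[C@H](O)C2 | target

**Step count and risks**

Total step count: 10. Longest linear sequence: 8 steps (steps 1, 2, 3, 5, 6, 7, 9, 10).

Steps most likely to fail:

1. Step 7. The vinyl ether has no hydrogen-bond donor, so the catalyst holds only the quinone methide, and facial discrimination at the methide carbon may be poor. The stereocentres of ring F may also work against the catalyst, and the acid may consume vinyl ether by adding the hydroxyl groups of 9 to it. Fallback: the same quinone methide is generated under basic conditions and its facial selectivity is controlled by an auxiliary on the enol ether. The fallback sets out from 4 and 5. Aldehyde 5 is converted with di-tert-butyl dicarbonate, i-Pr2NEt and catalytic 4-(dimethylamino)pyridine into tert-butyl 5-(benzyloxy)-2-formylphenyl carbonate F1. (1S,2R)-2-Phenylcyclohexanol is vinylated by Hg(OAc)2-catalysed exchange with 10 to give (1S,2R)-2-phenylcyclohexyl vinyl ether F2. Aryllithium 7, made from 4 as in step 5, is added at −78 °C to F1 in the presence of F2, MgBr2·OEt2 is added and the mixture is warmed. The alkoxide takes over the carbonate group, tert-butyl carbonate leaves from the benzylic position, and quinone methide 11 should add F2 endo on the face left open by the phenyl group, giving the acetal (2R,4R)-7-(benzyloxy)-2-[(1S,2R)-2-phenylcyclohexyloxy]-4-(hexa-O-benzyl-epigallocatechin-8-yl)chroman F3. F3 takes the place of 12 under the conditions of step 9 and comes back to the route at 18. The (1R,2S) auxiliary would be used if the induction has the other sense.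

2. Step 9. The 2,4-trans selectivity may be lost if the aryl group is delivered within a contact ion pair on the face of the departing ethoxide. It may also be lost if the acid reopens ring C at the benzylic C2–O1 bond and the flavan equilibrates to the more stable 2,4-cis isomer. Endocyclic cleavage of the acetal is a further competing pathway. Fallback: C2 is set by a reagent-controlled reduction and ring C is reclosed at O1–C2 by inversion. The fallback sets out from 12. Hydrolysis (AcOH–H2O–THF) gives the lactol 7-(benzyloxy)-4-(hexa-O-benzyl-epigallocatechin-8-yl)chroman-2-ol F4. Aryllithium 14 (2.5 equiv, THF, −78 °C) adds to its open aldehyde form to give the phenol diol 1-[3,4-bis(benzyloxy)phenyl]-3-[4-(benzyloxy)-2-hydroxyphenyl]-3-(hexa-O-benzyl-epigallocatechin-8-yl)propan-1-ol F5 as carbinol epimers. MnO2 in CH2Cl2 oxidises the electron-rich benzylic alcohol to the hydroxy ketone F6. Corey–Bakshi–Shibata reduction with (S)-1-methyl-3,3-diphenyltetrahydro-1H,3H-pyrrolo[1,2-c][1,3,2]oxazaborole and BH3·SMe2 should give the (1R)-carbinol F7. Mitsunobu cyclisation (PPh3, diisopropyl azodicarboxylate) with inversion at the carbinol carbon gives the (2S,4R)-flavan and comes back to the route at 18.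

3. Step 5. In the lithium alkoxide the silyl group may migrate from the phenol oxygen to the new alkoxide, and loss of silanolate would then form the quinone methide while aryllithium is still present. Addition to the hindered ortho-silyloxy aldehyde may also be slow enough for the aryllithium to attack benzylic positions. Fallback: the silyl group is removed from the sequence. The fallback sets out from 4 and 5. Aldehyde 5 is deprotonated with NaH in THF to sodium 5-(benzyloxy)-2-formylphenolate F8. Aryllithium 7, made from 4 as in step 5, is added to F8 at −78 → −20 °C. Work-up with aq NH4Cl gives the diol directly, so the fallback bypasses 6 and 8 and comes back to the route at 9.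

**Further compounds**

F1 | step 7 | tert-butyl 5-(benzyloxy)-2-formylphenyl carbonate | O=Cc1ccc(OCc2ccccc2)cc1OC(=O)OC(C)(C)C
F2 | step 7 | (1S,2R)-2-phenylcyclohexyl vinyl ether | C=CO[C@H]1CCCC[C@@H]1c1ccccc1
F3 | step 7 | (2R,4R)-7-(benzyloxy)-2-[(1S,2R)-2-phenylcyclohexyloxy]-4-(hexa-O-benzyl-epigallocatechin-8-yl)chroman | c1ccccc1COc1ccc2c(c1)O[C@@H](O[C@H]4CCCC[C@@H]4c4ccccc4)C[C@H]2c1c(OCc3ccccc3)cc(OCc3ccccc3)c2c1O[C@H](c1cc(OCc3ccccc3)c(OCc3ccccc3)c(OCc3ccccc3)c1)[C@H](OCc3ccccc3)C2
F4 | step 9 | (4R)-7-(benzyloxy)-4-(hexa-O-benzyl-epigallocatechin-8-yl)chroman-2-ol (lactol, C2 epimers) | c1ccccc1COc1ccc2c(c1)OC(O)C[C@H]2c1c(OCc3ccccc3)cc(OCc3ccccc3)c2c1O[C@H](c1cc(OCc3ccccc3)c(OCc3ccccc3)c(OCc3ccccc3)c1)[C@H](OCc3ccccc3)C2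
F5 | step 9 | 1-[3,4-bis(benzyloxy)phenyl]-3-[4-(benzyloxy)-2-hydroxyphenyl]-3-(hexa-O-benzyl-epigallocatechin-8-yl)propan-1-ol (carbinol epimers) | OC(c1ccc(OCc3ccccc3)c(OCc3ccccc3)c1)C[C@H](c1ccc(OCc3ccccc3)cc1O)c1c(OCc3ccccc3)cc(OCc3ccccc3)c2c1O[C@H](c1cc(OCc3ccccc3)c(OCc3ccccc3)c(OCc3ccccc3)c1)[C@H](OCc3ccccc3)C2
F6 | step 9 | 1-[3,4-bis(benzyloxy)phenyl]-3-[4-(benzyloxy)-2-hydroxyphenyl]-3-(hexa-O-benzyl-epigallocatechin-8-yl)propan-1-one | O=C(c1ccc(OCc3ccccc3)c(OCc3ccccc3)c1)C[C@H](c1ccc(OCc3ccccc3)cc1O)c1c(OCc3ccccc3)cc(OCc3ccccc3)c2c1O[C@H](c1cc(OCc3ccccc3)c(OCc3ccccc3)c(OCc3ccccc3)c1)[C@H](OCc3ccccc3)C2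
F7 | step 9 | (1R)-1-[3,4-bis(benzyloxy)phenyl]-3-[4-(benzyloxy)-2-hydroxyphenyl]-3-(hexa-O-benzyl-epigallocatechin-8-yl)propan-1-ol | O[C@@H](c1ccc(OCc3ccccc3)c(OCc3ccccc3)c1)C[C@H](c1ccc(OCc3ccccc3)cc1O)c1c(OCc3ccccc3)cc(OCc3ccccc3)c2c1O[C@H](c1cc(OCc3ccccc3)c(OCc3ccccc3)c(OCc3ccccc3)c1)[C@H](OCc3ccccc3)C2
F8 | step 5 | sodium 5-(benzyloxy)-2-formylphenolate | [Na+].[O-]c1cc(OCc2ccccc2)ccc1C=O
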